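A small charge of initiator, 0.68 mM against 1.4 mM in the red run, and you ask for a quick number on the target, with the hunch that the pace falls with the square root of the charge. I reckon the same way.

common to all: starting material 0.10 M
- red: partner 0.30 M; initiator 1.4 mM; run made earlier
- flask: partner 0.300 M; initiator 0.68 mM; time 10 h

red run (percent of the starting material charged)

| time / min | target / % |
|---|---|
| 10.0 | 0.1 |
| 15.0 | 0.6 |
| 25.0 | 2.9 |
| 40.0 | 2.1 |
| 80.0 | 6.9 |
| 120 | 9.3 |

(readings scatter by 1 percentage point)

- percentages count the starting material that a species holds: one ended chains A counts as two
- the numbers in the tables scatter by 1 percentage point (one standard deviation)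
- what may be going on: 2 first chain carrier -> ended chains A; target <-> isomer of the product; initiator -> 2 initiating radical; starting material + second chain carrier -> by-product + first chain carrier; partner + first chain carrier -> target + second chain carrier; 2 second chain carrier -> ended chains B; starting material + initiating radical -> capped initiator + first chain carrier
- no earlier run changes the charge of initiator; that part of a forecast is a guess

* amount of target in percent of the starting material charged, at 1.0 h, 3.0 h, 6.0 h and 10 h

If chains end when two carriers meet, as the scheme offers, the pace goes with the square root of the charge, which is half order in initiator. No earlier run tests this, so it is a guess. I carry it as the root factor, the square root of the flask's charge over the red charge. In powers of ten the flask's charge lies 0.314 below the red one, and the pace lies 0.157 below, so the root factor is 0.697.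

The red readings scatter by 1 percentage point, so the dip at 40.0 min says little. I draw a straight line from the start through the last reading, 9.3% at 120 min. Scaled by the root factor, that line gives 3.24% at 1.0 h, and I commit to that figure. The same line reaches 32.4% at 10 h, but it counts no slowing and no passage of target to its isomer, and the red run gives no rate for either. I hold that late figure loosely.

The forecast reads 3.3%, 9.2%, 16% and 23%, and says of its scaling: “That square-root scaling is assumed, because no run tests it.” It stands close to my figure at 1.0 h and lower than my line at 10 h.

The flask gives 3.40%, 8.80%, 15.7% and 24.2%.

    2 first chain carrier → ended chains A (k = 2.30 × 10⁸ /M/s)
    target ⇌ isomer of the product (K = 0.570, k = 0.260 /h)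
    initiator → 2 initiating radical (k = 9.70 × 10⁻⁴ /h)
    starting material + second chain carrier → by-product + first chain carrier (k = 23000 /M/s)
    partner + first chain carrier → target + second chain carrier (k = 1.50 × 10⁷ /M/h)
    2 second chain carrier → ended chains B (k = 8.00 × 10⁷ /M/s)
    starting material + initiating radical → capped initiator + first chain carrier (k = 2.40 × 10⁶ /M/s)

At 4.79 h the flask makes target 2.79 times faster than it uses it up, while the forward step from target to its isomer alone has a half-life of 2.7 h, short against the 10 h of the flask. At 10 h the root-factor line stands at 32.4%, higher than the 24.2% of target in the flask, and target and isomer of the product together hold 35.3%.

(The data stem from a simulated flask from invented constants; the scatter is artificial.)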